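Percent per minute squared is the unit the red run reads in: from 80.0 min to 150 min time grows 1.88-fold and target 3.23-fold, near the square of the time factor, 3.52. So at 25 °C the catalyst is read as still switching on while it works, an induction period.

| flask | starting material | precatalyst | temperature | remark | time |
|---|---|---|---|---|---|
| red | 0.15 M | 7.6 mol% | 25 °C | run made earlier |  |
| teal | 0.22 M | 7.6 mol% | 60 °C | run made earlier |  |
| birch | 0.30 M | 7.6 mol% |  | at 90 °C until 5.0 min, from then on at 30 °C | 10 min |
| elm | 0.30 M | 7.6 mol% | 90 °C |  | 10 min |
| oak | 0.30 M | 7.6 mol% | 60 °C |  | 10 min |
| cedar | 0.30 M | 7.6 mol% | 30 °C |  | 10 min |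

| run | time / min | target / % | starting material / % |
|---|---|---|---|
| red | 40.0 | 1.0 | 98.8 |
| red | 80.0 | 3.1 | 96.9 |
| red | 120 | 6.3 | 93.1 |
| red | 150 | 10.0 | 89.8 |
| teal | 6.00 | 8.9 | 89.8 |
| teal | 12.0 | 17.6 | 76.0 |
| teal | 20.0 | 22.3 | 60.9 |
| teal | 25.0 | 23.5 | 53.2 |

(readings scatter by 0.3 percentage points)

- the flask that comes out highest in amount of target, in percent of the starting material charged, or "all alike" when all lie within 1.5 percentage points (birch / elm / oak / cedar / all alike)
- target at the end, in percent of the starting material charged, birch
- target at the end, in percent of the starting material charged, elm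
- target at the end, in percent of the starting material charged, oak
- target at the end, in percent of the starting material charged, cedar

- the numbers in the tables scatter with a standard deviation of 0.3 percentage points

The teal run at 60 °C reads differently: target stands at 8.9 % after 6.00 min and 17.6 % after 12.0 min, so the switching-on is over within the first reading. Two chemists dispute what that levelling means, and the question is birch, which is cooled from 90 °C to 30 °C at 5.0 min.

The first says the precatalyst has turned over one way and stays on, so the hot stage hands birch a working catalyst. He gives the forecast: oak highest, with birch 9.5 %, elm 3.3 %, oak 20 % and cedar 0.3 %. Of birch he says: “the activated catalyst then adds about 4% at 30 °C with little decay”.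

The second says the levelling may be a ceiling, a share of catalyst that depends on temperature and may sink on heating; the two runs cannot separate these views. Then birch enters the cold stage much like a fresh cold flask at that time, and its gain follows the square law. Her quantity is the cold share, the part of a cold flask's end target that a square law makes after the change: 75.0 %. On the forecast's cedar that is 0.23 points, far from his gain. Taking the forecast's elm level for the hot stage, her own reckoning for birch is 3.53 %, not his number.

The simulation runs on this scheme:

    target ⇌ isomer of the product (K = 8.30, k = 0.0653 /min, Ea = 108 kJ/mol, ΔH = 7.00 kJ/mol)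
    starting material + free catalyst → spent catalyst (k = 0.0104 /M/min, Ea = 73.0 kJ/mol)
    starting material + free catalyst ⇌ target + free catalyst, rate k3*[starting material]*[free catalyst] forward; the back reaction follows from the equilibrium constant (K = 25.0, k = 9.34 /M/min, Ea = 66.0 kJ/mol, ΔH = 1.00 kJ/mol)
    precatalyst ⇌ free catalyst (K = 0.217, k = 0.0855 /min, Ea = 94.0 kJ/mol, ΔH = −84.0 kJ/mol)
    (constants at 60 °C)

Birch ends at 2.51 %, less than the forecast's 9.5 %, elm at 3.11 %, cedar at 0.294 %, and oak comes out highest at 19.7 %. At the change birch held 1.74 % of the catalyst charged as free catalyst, with 98.0 % still precatalyst; cedar then held 1.47 %. The cold share of cedar's end is 0.22 points; cedar gained 0.22 points after that time, and birch 0.21 points. The first chemist's rising catalyst is what cedar shows, more free catalyst at 2.92 % after 10.0 min than 1.47 % after 5.00 min. The second chemist's ceiling is what oak shows, with free catalyst at 16.1 % after 5.00 min, 17.5 % after 10.0 min and 17.6 % after 100 min, when 81.0 % is still precatalyst.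

All runs are simulated on assumed constants.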